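The cyclohexane ring is cut at C1–C6 and C4–C5 (quinic acid numbering). The four-carbon unit C1–C4 is a furanose-type lactol made from the L-glutamic acid-derived lactone acid, in which the C1 oxygen masks the C4 aldehyde; C5–C6 comes from vinyltriphenylphosphonium bromide. One Schweizer annulation joins them: the C1 ester enolate adds to the vinyl salt (C1–C6) and the resulting ylide olefinates the unmasked C4 aldehyde (C4=C5), so that the tetrahydrofuran ring oxygen becomes the tertiary C1 hydroxyl. The step exploits the 1,4 relationship across the cyclohexane ring between the C1 carbinol carbon and the oxygenated C4. Hydroxyl-directed epoxidation and lactonisation by the C1 carboxyl then set C4 and C5.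

Key step: step 5

Remark: ring carbons of the carbocycles are numbered as in quinic acid (C1 carbinol and carboxyl carbon, C3 the free secondary hydroxyl of the target, C4 and C5 the ester carbons); α is the face of the 1-, 3- and 4-oxygen atoms, β that of the carboxyl group and the 5-oxygen. Compounds 1, 6 and 13 are taken as commercial.

Step 1
Reactants: 1 (S)-5-oxotetrahydrofuran-2-carboxylic acid
Product: 2 tert-butyl (S)-5-oxotetrahydrofuran-2-carboxylate
Conditions: Cl3CC(=NH)OtBu, BF3·OEt2 (cat.), CH2Cl2–cyclohexane, rt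
Reagents that add atoms: tert-butyl 2,2,2-trichloroacetimidate, CC(C)(C)OC(=N)C(Cl)(Cl)Cl
Why: Acid-catalysed imidate esterification transfers a tert-butyl group to the carboxylic acid under conditions that should leave the lactone and the stereocentre untouched.

Step 2
Reactants: 2 tert-butyl (S)-5-oxotetrahydrofuran-2-carboxylate
Product: 3 tert-butyl (2S,4R)-4-hydroxy-5-oxotetrahydrofuran-2-carboxylate
Conditions: NaN(SiMe3)2 (1.05 equiv), THF, −78 °C; 2-(phenylsulfonyl)-3-phenyloxaziridine, −78 °C; AcOH
Reagents that add atoms: (±)-trans-2-(phenylsulfonyl)-3-phenyloxaziridine, O=S(=O)(c1ccccc1)N1OC1c1ccccc1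
Why: Kinetic enolisation should occur at the lactone α-CH2 and not at the hindered proton next to the tert-butyl ester, and Davis enolate hydroxylation should then deliver oxygen anti to the C2 ester group, which sets the future C3 carbinol centre (4R, trans); the minor cis isomer is removed by chromatography.

Step 3
Reactants: 3 tert-butyl (2S,4R)-4-hydroxy-5-oxotetrahydrofuran-2-carboxylate
Product: 4 tert-butyl (2S,4R)-4-(benzyloxy)-5-oxotetrahydrofuran-2-carboxylate
Conditions: BnBr, Ag2O, CH2Cl2, rt, dark
Reagents that add atoms: benzyl bromide, BrCc1ccccc1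
Why: Silver oxide-promoted Williamson benzylation of an α-hydroxy lactone runs under nearly neutral conditions, so the lactone, the ester and the α-stereocentre should not be disturbed.

Step 4
Reactants: 4 tert-butyl (2S,4R)-4-(benzyloxy)-5-oxotetrahydrofuran-2-carboxylate
Product: 5 tert-butyl (2S,4R)-4-(benzyloxy)-5-hydroxytetrahydrofuran-2-carboxylate (lactol, both anomers)
Conditions: iBu2AlH (1.1 equiv), CH2Cl2, −78 °C; aq. KNaC4H4O6
Reagents that add atoms: none
Why: In this partial lactone reduction iBu2AlH should add once to the γ-lactone at −78 °C and the aluminium lactolate should survive until work-up, while the hindered tert-butyl ester does not react.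

Step 5
Reactants: 5 tert-butyl (2S,4R)-4-(benzyloxy)-5-hydroxytetrahydrofuran-2-carboxylate, 6 vinyltriphenylphosphonium bromide
Product: 9 tert-butyl (1R,5R)-5-(benzyloxy)-1-hydroxycyclohex-3-ene-1-carboxylate, via dilithium dianion 7 (not isolated), via phosphorus ylide 8 (not isolated)
Conditions: LiN(iPr)2 (2.2 equiv), THF, −78 °C; 6 (1.05 equiv), −78 °C → rt, then 60 °C; H2O
Reagents that add atoms: none
Why: Two equivalents of base should convert 5 into the lithium lactolate ester enolate 7, whose enolate carbon C1 adds to the vinylphosphonium salt in a Michael addition (C1–C6) to give the non-stabilised ylide 8; the lactolate then ring-opens to the C4 aldehyde, which the ylide carbon C5 captures in an intramolecular Wittig olefination (C4=C5) with loss of Ph3PO. The closest known reaction type is the Schweizer annulation, the Michael addition of a carbanion to a vinylphosphonium salt followed by intramolecular Wittig reaction, which is established for cyclopentenes and cyclohexenes from carbanions that carry a carbonyl group in the chain. The six-membered carbocycle is closed by 6-exo-trig attack of C5 on the aldehyde carbon through a ring-fused oxaphosphetane, so that the ring alkene is necessarily cis and no stereocentre arises at C4 or C5. The one new stereocentre, C1, is controlled by the C3 benzyloxy group: the salt should approach the planar enolate on the face of the tetrahydrofuran envelope opposite to C3–OBn and to the lithium lactolate that chelation holds cis to it, which puts C6 trans to O3 and, once the ring oxygen has become the C1 hydroxyl, the 1-OH cis to the 3-OBn. The step needs C- over O-alkylation, secured by the higher nucleophilicity of the last-formed enolate carbon towards one equivalent of salt, and an aldehyde that never meets the amide base, secured by the lactolate, which stays closed until C1 is quaternary.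

Step 6
Reactants: 9 tert-butyl (1R,5R)-5-(benzyloxy)-1-hydroxycyclohex-3-ene-1-carboxylate
Product: 11 (1S,3R,4R,5R)-3-(benzyloxy)-1,4-dihydroxy-6-oxabicyclo[3.2.1]octan-7-one (3-O-benzyl-1,5-quinide), via cis-epoxide 10 (not isolated)
Conditions: VO(acac)2 (5 mol %), t-BuOOH (1.5 equiv), CH2Cl2, 0 °C → rt; then CF3CO2H, 0 °C → rt
Reagents that add atoms: tert-butyl hydroperoxide, CC(C)(C)OO
Why: The tertiary C1 hydroxyl should bind vanadium and deliver the peroxide oxygen to the α face of the homoallylic alkene (hydroxyl-directed epoxidation), and under acid the tert-butyl ester carbonyl, axial on the β face, should open epoxide 10 at C5 with inversion and lose isobutene (epoxy ester lactonisation), which sets the C5 oxygen β and leaves the C4 hydroxyl α, a β-epoxide being unable to lactonise.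

Step 7
Reactants: 11 (1S,3R,4R,5R)-3-(benzyloxy)-1,4-dihydroxy-6-oxabicyclo[3.2.1]octan-7-one
Product: 12 benzyl (1R,3R,4S,5R)-3-(benzyloxy)-1,4,5-trihydroxycyclohexane-1-carboxylate (benzyl 3-O-benzylquinate)
Conditions: BnOH (10 equiv), NaOCH2Ph (0.2 equiv), THF, 0 °C; AcOH
Reagents that add atoms: benzyl alcohol, OCc1ccccc1
Why: Benzyloxide-catalysed transesterification should open the strained bicyclic γ-lactone at the acyl carbon, so that C5 keeps its configuration, the 5-hydroxyl is set free and the carboxyl group is masked as a benzyl ester.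

Step 8
Reactants: 12 benzyl (1R,3R,4S,5R)-3-(benzyloxy)-1,4,5-trihydroxycyclohexane-1-carboxylate, 13 4-(benzyloxy)-3-methoxybenzoic acid
Product: 14 benzyl (1S,3R,4R,5R)-3-(benzyloxy)-4,5-bis{[4-(benzyloxy)-3-methoxybenzoyl]oxy}-1-hydroxycyclohexane-1-carboxylate
Conditions: 13 (2.6 equiv), DCC (3 equiv), DMAP (1 equiv), CH2Cl2, 0 °C → rt
Reagents that add atoms: none
Why: Steglich esterification should acylate the two secondary hydroxyls at C4 and C5, whereas the tertiary C1 hydroxyl next to the ester is too hindered to react.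

Step 9
Reactants: 14 benzyl (1S,3R,4R,5R)-3-(benzyloxy)-4,5-bis{[4-(benzyloxy)-3-methoxybenzoyl]oxy}-1-hydroxycyclohexane-1-carboxylate
Product: 15 Burkinabin C, (1S,3R,4R,5R)-1,3-dihydroxy-4,5-bis[(4-hydroxy-3-methoxybenzoyl)oxy]cyclohexane-1-carboxylic acid
Conditions: H2 (1 atm), Pd(OH)2/C, EtOAc–MeOH, rt
Reagents that add atoms: none
Why: Catalytic hydrogenolysis should cleave the benzyl ester, the C3 benzyl ether and both aryl benzyl ethers in one operation under neutral conditions that leave the two aroyl esters in place and do not promote acyl migration.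

Compound list
1 | (S)-5-oxotetrahydrofuran-2-carboxylic acid | O=C(O)[C@@H]1CCC(=O)O1 | starting material
2 | tert-butyl (S)-5-oxotetrahydrofuran-2-carboxylate | CC(C)(C)OC(=O)[C@@H]1CCC(=O)O1 | intermediate
3 | tert-butyl (2S,4R)-4-hydroxy-5-oxotetrahydrofuran-2-carboxylate (hydroxyl trans to the ester) | CC(C)(C)OC(=O)[C@@H]1C[C@@H](O)C(=O)O1 | intermediate
4 | tert-butyl (2S,4R)-4-(benzyloxy)-5-oxotetrahydrofuran-2-carboxylate | CC(C)(C)OC(=O)[C@@H]1C[C@@H](OCc2ccccc2)C(=O)O1 | intermediate
5 | tert-butyl (2S,4R)-4-(benzyloxy)-5-hydroxytetrahydrofuran-2-carboxylate (lactol, both anomers) | CC(C)(C)OC(=O)[C@@H]1C[C@@H](OCc2ccccc2)C(O)O1 | intermediate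
6 | vinyltriphenylphosphonium bromide | C=C[P+](c1ccccc1)(c1ccccc1)c1ccccc1.[Br-] | starting material
7 | dilithium salt of 5 (lactolate and tert-butyl ester enolate) | [Li+].[Li+].CC(C)(C)OC([O-])=C1C[C@@H](OCc2ccccc2)C([O-])O1 | intermediate
8 | lithium lactolate of tert-butyl 4-(benzyloxy)-5-hydroxy-2-[2-(triphenylphosphoranylidene)ethyl]tetrahydrofuran-2-carboxylate (ylide side chain trans to the benzyloxy group) | [Li+].[O-]C1O[C@@](CC=P(c2ccccc2)(c2ccccc2)c2ccccc2)(C(=O)OC(C)(C)C)C[C@H]1OCc1ccccc1 | intermediate
9 | tert-butyl (1R,5R)-5-(benzyloxy)-1-hydroxycyclohex-3-ene-1-carboxylate (hydroxyl cis to benzyloxy) | C1=C[C@H](OCc2ccccc2)C[C@@](O)(C(=O)OC(C)(C)C)C1 | intermediate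
10 | tert-butyl 5-(benzyloxy)-3-hydroxy-7-oxabicyclo[4.1.0]heptane-3-carboxylate, epoxide oxygen on the same face as the 3-hydroxyl and the 5-benzyloxy group (4α,5α-epoxide of 9) | O1[C@H]2C[C@](O)(C(=O)OC(C)(C)C)C[C@@H](OCc3ccccc3)[C@@H]12 | intermediate
11 | (1S,3R,4R,5R)-3-(benzyloxy)-1,4-dihydroxy-6-oxabicyclo[3.2.1]octan-7-one (3-O-benzyl-1,5-quinide) | O=C1O[C@@H]2C[C@@]1(O)C[C@@H](OCc1ccccc1)[C@H]2O | intermediate
12 | benzyl (1R,3R,4S,5R)-3-(benzyloxy)-1,4,5-trihydroxycyclohexane-1-carboxylate (benzyl 3-O-benzylquinate) | O[C@@H]1[C@H](OCc2ccccc2)C[C@@](O)(C(=O)OCc2ccccc2)C[C@H]1O | intermediate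
13 | 4-(benzyloxy)-3-methoxybenzoic acid | COc1cc(C(=O)O)ccc1OCc1ccccc1 | starting material
14 | benzyl (1S,3R,4R,5R)-3-(benzyloxy)-4,5-bis{[4-(benzyloxy)-3-methoxybenzoyl]oxy}-1-hydroxycyclohexane-1-carboxylate | COc1cc(C(=O)O[C@@H]2[C@H](OCc3ccccc3)C[C@@](O)(C(=O)OCc3ccccc3)C[C@H]2OC(=O)c2ccc(OCc3ccccc3)c(OC)c2)ccc1OCc1ccccc1 | intermediate
15 | Burkinabin C, (1S,3R,4R,5R)-1,3-dihydroxy-4,5-bis[(4-hydroxy-3-methoxybenzoyl)oxy]cyclohexane-1-carboxylic acid | COc1cc(C(=O)O[C@@H]2[C@H](O)C[C@@](O)(C(=O)O)C[C@H]2OC(=O)c2ccc(O)c(OC)c2)ccc1O | target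

Total step count: 9. Longest linear sequence: 9 steps (1 to 15).

Steps most likely to fail

1. Step 5. What may go wrong: the lactolate oxygen may attack the vinylphosphonium salt in place of the enolate carbon, or the ylide may be quenched before the lactolate opens, so that the ring does not close; the facial bias at C1 may also be weak. The fallback sets out from 5 and comes back at 9, and forms the two bonds in separate operations. Dianion 7 should be C-alkylated with allyl bromide to give tert-butyl (2R,4R)-2-allyl-4-(benzyloxy)-5-hydroxytetrahydrofuran-2-carboxylate F1. Wittig methylenation of this lactol with Ph3P=CH2 (from Ph3PCH3Br and KOtBu, THF) should give the open-chain diene tert-butyl (2R,4R)-2-allyl-4-(benzyloxy)-2-hydroxyhex-5-enoate F2, at which stage C1 epimers can be separated. Ring-closing metathesis with the second-generation Grubbs catalyst (CH2Cl2, 40 °C) should then close C4=C5 and give 9.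

2. Step 2. What may go wrong: the base may remove the proton next to the tert-butyl ester in competition with the lactone α-proton, which erodes the only stereocentre and gives mixtures, or the hydroxylation may be poorly trans-selective. The fallback sets out from 1 and comes back at 4, and carries the carboxyl carbon at the alcohol oxidation level while the oxygen is introduced.
 - Reduction of 1 with BH3·SMe2 should give (S)-5-(hydroxymethyl)dihydrofuran-2(3H)-one F3.
 - TBDPSCl and imidazole should give (S)-5-{[(tert-butyldiphenylsilyl)oxy]methyl}dihydrofuran-2(3H)-one F4, which has no competing acidic proton and a large group at C5.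
 - Enolate hydroxylation (NaN(SiMe3)2, Davis oxaziridine) should give (3R,5S)-5-{[(tert-butyldiphenylsilyl)oxy]methyl}-3-hydroxydihydrofuran-2(3H)-one F5.
 - BnBr and Ag2O should give (3R,5S)-3-(benzyloxy)-5-{[(tert-butyldiphenylsilyl)oxy]methyl}dihydrofuran-2(3H)-one F6.
 - HF·pyridine should give (3R,5S)-3-(benzyloxy)-5-(hydroxymethyl)dihydrofuran-2(3H)-one F7.
 - Oxidation with TEMPO and PhI(OAc)2 in MeCN–H2O should give (2S,4R)-4-(benzyloxy)-5-oxotetrahydrofuran-2-carboxylic acid F8.
 - Esterification with tert-butyl 2,2,2-trichloroacetimidate should give 4.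

3. Step 7. What may go wrong: the transesterification may stop at an equilibrium mixture, and the hydroxy ester may close back to the lactone on work-up or on silica. The fallback sets out from 11 and comes back at 12, and replaces the equilibrium by an irreversible opening. Saponification with LiOH (THF–H2O, 0 °C) and careful acidification should give (1R,3R,4S,5R)-3-(benzyloxy)-1,4,5-trihydroxycyclohexane-1-carboxylic acid F9. Selective O-alkylation of its carboxylate (Cs2CO3, BnBr, DMF, rt) should give 12.

Further compounds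
F1 | step 5 | tert-butyl (2R,4R)-2-allyl-4-(benzyloxy)-5-hydroxytetrahydrofuran-2-carboxylate | CC(C)(C)OC(=O)[C@@]1(CC=C)C[C@@H](OCc2ccccc2)C(O)O1
F2 | step 5 | tert-butyl (2R,4R)-2-allyl-4-(benzyloxy)-2-hydroxyhex-5-enoate | C=C[C@H](OCc1ccccc1)C[C@](O)(CC=C)C(=O)OC(C)(C)C
F3 | step 2 | (S)-5-(hydroxymethyl)dihydrofuran-2(3H)-one | OC[C@@H]1CCC(=O)O1
F4 | step 2 | (S)-5-{[(tert-butyldiphenylsilyl)oxy]methyl}dihydrofuran-2(3H)-one | CC(C)(C)[Si](OC[C@@H]1CCC(=O)O1)(c1ccccc1)c1ccccc1
F5 | step 2 | (3R,5S)-5-{[(tert-butyldiphenylsilyl)oxy]methyl}-3-hydroxydihydrofuran-2(3H)-one | CC(C)(C)[Si](OC[C@@H]1C[C@@H](O)C(=O)O1)(c1ccccc1)c1ccccc1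
F6 | step 2 | (3R,5S)-3-(benzyloxy)-5-{[(tert-butyldiphenylsilyl)oxy]methyl}dihydrofuran-2(3H)-one | CC(C)(C)[Si](OC[C@@H]1C[C@@H](OCc2ccccc2)C(=O)O1)(c1ccccc1)c1ccccc1
F7 | step 2 | (3R,5S)-3-(benzyloxy)-5-(hydroxymethyl)dihydrofuran-2(3H)-one | OC[C@@H]1C[C@@H](OCc2ccccc2)C(=O)O1
F8 | step 2 | (2S,4R)-4-(benzyloxy)-5-oxotetrahydrofuran-2-carboxylic acid | O=C(O)[C@@H]1C[C@@H](OCc2ccccc2)C(=O)O1
F9 | step 7 | (1R,3R,4S,5R)-3-(benzyloxy)-1,4,5-trihydroxycyclohexane-1-carboxylic acid | O[C@@H]1[C@H](OCc2ccccc2)C[C@@](O)(C(=O)O)C[C@H]1O
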